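**Retrosynthetic overview** (labdane numbering: ring A = C1–C5 and C10; ring B = C5–C10; side chain C11–C16)
1. Last bonds: O–Si at C8, then C12–C13 by lithiation–borylation of a C12 boronic ester with the carbamate of (S)-but-3-en-2-ol (sets C13), then C11=C12 by boron–Wittig on a C9 aldehyde.
2. Key disconnection: in ring B, C5 and C8 are para, C8 carries the only oxygen and C9 carries C11. With a C6=C7 bond added, ring B is the cycloadduct of a 1-silyloxy-1-methyl diene (C5=C6–C7=C8) and an E-enal (C11(=O)–C9=C10).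
3. The chain C1–C4 of ring A is the tether from C5 to C10, so one intramolecular Diels–Alder reaction forms C5–C10 and C8–C9, closes rings A and B together, and sets C5, C8, C9 and C10 under the C3–Br stereocentre.
4. Acyclic trienal: C5=C6 by cross-metathesis, C9=C10 by carboalumination of an alkyne, C1–C2 by propargylation of a triflate, C3–Br by organocatalytic α-bromination of 3,3-dimethylpent-4-enal.
5. Ring order: no ring before step 11; rings A and B form at the same time.

Key step: step 11

Assumption: (S)-pent-4-en-2-ol (12) and (S)-but-3-en-2-ol (23) are bought as single enantiomers; the stereocentre of 12 only keeps 13 homogeneous and is erased in step 7.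

**Step 1**
Reactants: 1 methyl 3,3-dimethylpent-4-enoate
Product: 2 3,3-dimethylpent-4-enal
Conditions: i-Bu2AlH (1.05 equiv), CH2Cl2, −78 °C; aqueous potassium sodium tartrate
Reagents that add atoms: none
Why: DIBAL-H partial reduction of an ester, which should stop at the aluminium hemiacetal at −78 °C and give the aldehyde on hydrolysis; no stereocentre.

**Step 2**
Reactants: 2 3,3-dimethylpent-4-enal
Product: 4 (S)-2-bromo-3,3-dimethylpent-4-en-1-ol, via bromo aldehyde 3 (not isolated)
Conditions: (2R,5R)-2,5-diphenylpyrrolidine (20 mol %), PhCO2H (20 mol %), 4,4-dibromo-2,6-di-tert-butylcyclohexa-2,5-dien-1-one (1.0 equiv), H2O (2 equiv), CH2Cl2/pentane, −40 °C; then NaBH4, MeOH, −40 → 0 °C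
Reagents that add atoms: 4,4-dibromo-2,6-di-tert-butylcyclohexa-2,5-dien-1-one, CC(C)(C)C1=CC(Br)(Br)C=C(C(C)(C)C)C1=O
Why: Enamine-mediated organocatalytic α-bromination, in which the phenyl group of the C2-symmetric amine blocks one face of the E-enamine so that bromine enters from the open face and sets C3 as (S) in 3 (the spatial arrangement of (3R) in the target; β-quaternary aldehydes are known substrates), followed by immediate NaBH4 reduction to prevent racemisation.

**Step 3**
Reactants: 4 (S)-2-bromo-3,3-dimethylpent-4-en-1-ol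
Product: 5 (S)-2-bromo-3,3-dimethylpent-4-en-1-yl trifluoromethanesulfonate
Conditions: Tf2O (1.1 equiv), 2,6-lutidine (1.3 equiv), CH2Cl2, −78 °C; cold aqueous work-up, used at once
Reagents that add atoms: trifluoromethanesulfonic anhydride, O=S(=O)(OS(=O)(=O)C(F)(F)F)C(F)(F)F
Why: O-sulfonylation of a primary alcohol with a hindered pyridine base, which should leave the adjacent C–Br stereocentre untouched.

**Step 4**
Reactants: 5 (S)-2-bromo-3,3-dimethylpent-4-en-1-yl trifluoromethanesulfonate; 6 1-(trimethylsilyl)propyne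
Product: 9 (5R)-5-bromo-6,6-dimethyloct-7-en-1-yne, via lithiated silylpropyne 7 (not isolated), via silyl alkyne 8 (not isolated)
Conditions: 6, n-BuLi, THF, −78 °C; add 5, −78 → −40 °C; then MeOH, K2CO3 (0.2 equiv), rt
Reagents that add atoms: none
Why: SN2 alkylation of a primary triflate by the propargylic carbanion of 1-(trimethylsilyl)propyne at −78 °C, where substitution should outrun E2 loss of triflic acid, followed by methanolysis of the C–Si bond; C3 is not involved (S becomes R only through the CIP ranks).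

**Step 5**
Reactants: 9 (5R)-5-bromo-6,6-dimethyloct-7-en-1-yne
Product: 11 methyl (2E,6R)-6-bromo-3,7,7-trimethylnona-2,8-dienoate, via alkenylalane 10 (not isolated)
Conditions: Me3Al (2.5 equiv), Cp2ZrCl2 (0.25 equiv), H2O (1 equiv), CH2Cl2, −20 °C; then ClCO2Me, −20 °C → rt
Reagents that add atoms: trimethylaluminium, C[Al](C)C; methyl chloroformate, COC(=O)Cl
Why: Negishi carboalumination adds CH3–Al syn across the terminal alkyne with methyl on the internal carbon, and acylation of the alkenyl–Al bond with retention fixes the E-trisubstituted enoate (C9=C10); the monosubstituted alkene and the hindered bromide should be inert at −20 °C.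

**Step 6**
Reactants: 11 methyl (2E,6R)-6-bromo-3,7,7-trimethylnona-2,8-dienoate; 12 (S)-pent-4-en-2-ol
Product: 13 methyl (2E,6R,8E,11S)-6-bromo-11-hydroxy-3,7,7-trimethyldodeca-2,8-dienoate
Conditions: 12 (3 equiv), Hoveyda–Grubbs second-generation catalyst RuCl2(H2IMes)(=CH-C6H4-2-O-i-Pr) (5 mol %), 1,4-benzoquinone (10 mol %), CH2Cl2, 40 °C
Reagents that add atoms: none
Why: Olefin cross-metathesis between a vinyl group on a quaternary carbon (no homodimerisation) and an excess of an unhindered terminal alkene should be selective for the cross product and give the E-alkene (C5=C6) for steric reasons; the trisubstituted enoate does not take part.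

**Step 7**
Reactants: 13 methyl (2E,6R,8E,11S)-6-bromo-11-hydroxy-3,7,7-trimethyldodeca-2,8-dienoate
Product: 14 methyl (2E,6R,8E)-6-bromo-3,7,7-trimethyl-11-oxododeca-2,8-dienoate
Conditions: Dess–Martin periodinane (1.2 equiv), pyridine, CH2Cl2, 0 °C → rt
Reagents that add atoms: none
Why: Dess–Martin oxidation under buffered, non-enolising conditions should keep the β,γ-unsaturated ketone out of conjugation; the carbinol stereocentre is erased.

**Step 8**
Reactants: 14 methyl (2E,6R,8E)-6-bromo-3,7,7-trimethyl-11-oxododeca-2,8-dienoate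
Product: 15 methyl (2E,6R,8E,10Z)-6-bromo-3,7,7-trimethyl-11-[(triethylsilyl)oxy]dodeca-2,8,10-trienoate
Conditions: Et3SiOTf (1.2 equiv), Et3N (2 equiv), CH2Cl2, −78 → 0 °C; chromatography on Et3N-deactivated silica
Reagents that add atoms: triethylsilyl trifluoromethanesulfonate, CC[Si](CC)(CC)OS(=O)(=O)C(F)(F)F
Why: Soft enolisation (silyl triflate and amine) removes the doubly activated C7 proton and O-silylates the dienolate; the 10Z isomer (silyloxy cis to the vinyl group) should prevail because the E isomer presses the C8 methyl against the diene.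

**Step 9**
Reactants: 15 methyl (2E,6R,8E,10Z)-6-bromo-3,7,7-trimethyl-11-[(triethylsilyl)oxy]dodeca-2,8,10-trienoate
Product: 16 (2E,6R,8E,10Z)-6-bromo-3,7,7-trimethyl-11-[(triethylsilyl)oxy]dodeca-2,8,10-trien-1-ol
Conditions: i-Bu2AlH (2.2 equiv), CH2Cl2, −78 °C; aqueous potassium sodium tartrate
Reagents that add atoms: none
Why: DIBAL-H 1,2-reduction of an enoate to the allylic alcohol; silyl enol ether and secondary bromide should not react at −78 °C.

**Step 10**
Reactants: 16 (2E,6R,8E,10Z)-6-bromo-3,7,7-trimethyl-11-[(triethylsilyl)oxy]dodeca-2,8,10-trien-1-ol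
Product: 17 (2E,6R,8E,10Z)-6-bromo-3,7,7-trimethyl-11-[(triethylsilyl)oxy]dodeca-2,8,10-trienal
Conditions: MnO2 (activated, 15 equiv), CH2Cl2, 0 °C → rt; filtered, used directly
Reagents that add atoms: none
Why: MnO2 allylic oxidation is neutral and selective for the allylic alcohol, so the acid-labile silyl dienol ether and the E-enal geometry should be kept.

**Step 11**
Reactants: 17 (2E,6R,8E,10Z)-6-bromo-3,7,7-trimethyl-11-[(triethylsilyl)oxy]dodeca-2,8,10-trienal
Product: 18 (1S,2S,4aS,6R,8aR)-6-bromo-2,5,5,8a-tetramethyl-2-[(triethylsilyl)oxy]-1,2,4a,5,6,7,8,8a-octahydronaphthalene-1-carbaldehyde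
Conditions: toluene (0.01 M), BHT (5 mol %), base-washed glass, 80–100 °C
Reagents that add atoms: none
Why: Thermal, concerted but asynchronous normal-electron-demand [4+2] cycloaddition (type 1 intramolecular Diels–Alder): the HOMO of the 1-silyloxy diene (largest at C5) and the LUMO of the enal (largest at C10) let the C5–C10 bond lead and the C8–C9 bond follow. The closest known reaction type is the thermal cyclisation of terminally activated deca-2,8,10-trienals and -trienoates to trans-fused octalins, together with the known cycloadditions of 1-silyloxy dienes with enals. Ring A closes as the six-membered ring that holds the four-carbon tether C1–C4 (fused mode, tether anti), ring B as the cyclohexene made of the diene carbons C5–C8 and the dienophile carbons C9–C10. The E-enal fixes C9 relative to C10 (C11 cis to the C10 methyl), the 10Z enol ether fixes C8 (inside silyloxy group cis to H5, outside methyl trans), the endo formyl group with a chair-like tether gives the trans ring fusion, and the C3 bromine, equatorial in that chair, selects the diene face and so the absolute sense of C5, C8, C9 and C10. The step needs endo over exo selectivity, which the secondary-orbital preference of the enal at this mild temperature should give, and facial selectivity, which rests only on the equatorial preference of C–Br next to the gem-dimethyl carbon and is expected to be moderate, the axial-bromine diastereomer being removed by chromatography.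

**Step 12**
Reactants: 18 (1S,2S,4aS,6R,8aR)-6-bromo-2,5,5,8a-tetramethyl-2-[(triethylsilyl)oxy]-1,2,4a,5,6,7,8,8a-octahydronaphthalene-1-carbaldehyde; 19 bis[(pinacolato)boryl]methane
Product: 21 2-[(E)-2-[(1S,2S,4aS,6R,8aR)-6-bromo-2,5,5,8a-tetramethyl-2-[(triethylsilyl)oxy]-1,2,4a,5,6,7,8,8a-octahydronaphthalen-1-yl]ethenyl]-4,4,5,5-tetramethyl-1,3,2-dioxaborolane, via lithiated diborylmethane 20 (not isolated)
Conditions: 19, LiTMP (lithium 2,2,6,6-tetramethylpiperidide), THF, 0 °C; then 18, −78 °C → rt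
Reagents that add atoms: none
Why: Boron–Wittig olefination, in which the stabilised 1,1-diboryl carbanion adds to the aldehyde and eliminates a boron oxide unit to give the E-alkenyl boronate (C11=C12); its low basicity should spare the β-silyloxy aldehyde from elimination and C9 from epimerisation.

**Step 13**
Reactants: 21 the alkenyl boronate of step 12
Product: 22 2-{2-[(1S,2S,4aS,6R,8aR)-6-bromo-2,5,5,8a-tetramethyl-2-[(triethylsilyl)oxy]decahydronaphthalen-1-yl]ethyl}-4,4,5,5-tetramethyl-1,3,2-dioxaborolane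
Conditions: H2 (1–3 atm), PtO2 (10 mol %), EtOAc, rt
Reagents that add atoms: none
Why: Heterogeneous catalytic hydrogenation saturates C6=C7 and C11=C12 in one pass without creating a stereocentre; neutral PtO2 should leave C–Br, C–B and the silyl ether intact.

**Step 14**
Reactants: 23 (S)-but-3-en-2-ol
Product: 24 (S)-but-3-en-2-yl N,N-diisopropylcarbamate
Conditions: NaH (1.2 equiv), THF, 0 °C; i-Pr2NCOCl (1.1 equiv), reflux
Reagents that add atoms: N,N-diisopropylcarbamoyl chloride, CC(C)N(C(C)C)C(Cl)=O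
Why: O-carbamoylation of the sodium alkoxide; the stereocentre is not touched.

**Step 15**
Reactants: 22 the alkyl boronate of step 13; 24 (S)-but-3-en-2-yl N,N-diisopropylcarbamate
Product: 28 (3R)-5-[(1S,2S,4aS,6R,8aR)-6-bromo-2,5,5,8a-tetramethyl-2-[(triethylsilyl)oxy]decahydronaphthalen-1-yl]-3-methylpent-1-en-3-ol, via lithiated carbamate 25 (not isolated), via boronate complex 26 (not isolated), via tertiary boronic ester 27 (not isolated)
Conditions: 24 (1.3 equiv), s-BuLi (1.2 equiv), TMEDA, Et2O, −78 °C; add 22, −78 °C → rt; then H2O2, aqueous NaOH, THF, 0 °C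
Reagents that add atoms: hydrogen peroxide, OO
Why: Lithiation–borylation of a secondary allylic carbamate: the configurationally stable α-oxy allyllithium is borylated at the α-carbon with retention, the primary alkyl group migrates stereospecifically with loss of carbamate, and C–B oxidation with retention sets C13 as (R), the alkyl chain taking the place of the carbinol hydrogen of (S)-but-3-en-2-ol.

**Step 16**
Reactants: 28 the triethylsilyl ether of step 15
Product: 29 (1S,2S,4aS,6R,8aR)-6-bromo-1-[(3R)-3-hydroxy-3-methylpent-4-en-1-yl]-2,5,5,8a-tetramethyldecahydronaphthalen-2-ol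
Conditions: Bu4NF (3 equiv), THF, rt → 50 °C
Reagents that add atoms: none
Why: Fluoride-mediated cleavage of the Si–O bond under non-acidic conditions, which should spare the tertiary allylic alcohol and the equatorial neopentyl-type bromide.

**Compound list**
1 | methyl 3,3-dimethylpent-4-enoate | COC(=O)CC(C)(C)C=C | starting material
2 | 3,3-dimethylpent-4-enal | O=CCC(C)(C)C=C | intermediate
3 | (S)-2-bromo-3,3-dimethylpent-4-enal | O=C[C@@H](Br)C(C)(C)C=C | intermediate
4 | (S)-2-bromo-3,3-dimethylpent-4-en-1-ol | OC[C@@H](Br)C(C)(C)C=C | intermediate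
5 | (S)-2-bromo-3,3-dimethylpent-4-en-1-yl trifluoromethanesulfonate | O=S(=O)(OC[C@@H](Br)C(C)(C)C=C)C(F)(F)F | intermediate
6 | 1-(trimethylsilyl)propyne | CC#C[Si](C)(C)C | starting material
7 | [3-(trimethylsilyl)prop-2-yn-1-yl]lithium | [Li]CC#C[Si](C)(C)C | intermediate
8 | [(5R)-5-bromo-6,6-dimethyloct-7-en-1-yn-1-yl]trimethylsilane | C[Si](C)(C)C#CCC[C@@H](Br)C(C)(C)C=C | intermediate
9 | (5R)-5-bromo-6,6-dimethyloct-7-en-1-yne | C#CCC[C@@H](Br)C(C)(C)C=C | intermediate
10 | [(1E,5R)-5-bromo-2,6,6-trimethylocta-1,7-dien-1-yl]dimethylalumane | C[Al](C)/C=C(\C)CC[C@@H](Br)C(C)(C)C=C | intermediate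
11 | methyl (2E,6R)-6-bromo-3,7,7-trimethylnona-2,8-dienoate | COC(=O)/C=C(\C)CC[C@@H](Br)C(C)(C)C=C | intermediate
12 | (S)-pent-4-en-2-ol | C[C@H](O)CC=C | starting material
13 | methyl (2E,6R,8E,11S)-6-bromo-11-hydroxy-3,7,7-trimethyldodeca-2,8-dienoate | COC(=O)/C=C(\C)CC[C@@H](Br)C(C)(C)/C=C/C[C@H](C)O | intermediate
14 | methyl (2E,6R,8E)-6-bromo-3,7,7-trimethyl-11-oxododeca-2,8-dienoate | COC(=O)/C=C(\C)CC[C@@H](Br)C(C)(C)/C=C/CC(C)=O | intermediate
15 | methyl (2E,6R,8E,10Z)-6-bromo-3,7,7-trimethyl-11-[(triethylsilyl)oxy]dodeca-2,8,10-trienoate | COC(=O)/C=C(\C)CC[C@@H](Br)C(C)(C)/C=C/C=C(/C)O[Si](CC)(CC)CC | intermediate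
16 | (2E,6R,8E,10Z)-6-bromo-3,7,7-trimethyl-11-[(triethylsilyl)oxy]dodeca-2,8,10-trien-1-ol | OC/C=C(\C)CC[C@@H](Br)C(C)(C)/C=C/C=C(/C)O[Si](CC)(CC)CC | intermediate
17 | (2E,6R,8E,10Z)-6-bromo-3,7,7-trimethyl-11-[(triethylsilyl)oxy]dodeca-2,8,10-trienal | O=C/C=C(\C)CC[C@@H](Br)C(C)(C)/C=C/C=C(/C)O[Si](CC)(CC)CC | intermediate
18 | (1S,2S,4aS,6R,8aR)-6-bromo-2,5,5,8a-tetramethyl-2-[(triethylsilyl)oxy]-1,2,4a,5,6,7,8,8a-octahydronaphthalene-1-carbaldehyde | O=C[C@H]1[C@]2(C)CC[C@@H](Br)C(C)(C)[C@H]2C=C[C@]1(C)O[Si](CC)(CC)CC | intermediate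
19 | bis[(pinacolato)boryl]methane, 2,2'-methylenebis(4,4,5,5-tetramethyl-1,3,2-dioxaborolane) | CC1(C)OB(CB2OC(C)(C)C(C)(C)O2)OC1(C)C | starting material
20 | [bis(4,4,5,5-tetramethyl-1,3,2-dioxaborolan-2-yl)methyl]lithium | [Li]C(B1OC(C)(C)C(C)(C)O1)B1OC(C)(C)C(C)(C)O1 | intermediate
21 | 2-[(E)-2-[(1S,2S,4aS,6R,8aR)-6-bromo-2,5,5,8a-tetramethyl-2-[(triethylsilyl)oxy]-1,2,4a,5,6,7,8,8a-octahydronaphthalen-1-yl]ethenyl]-4,4,5,5-tetramethyl-1,3,2-dioxaborolane | CC1(C)OB(/C=C/[C@H]2[C@]3(C)CC[C@@H](Br)C(C)(C)[C@H]3C=C[C@]2(C)O[Si](CC)(CC)CC)OC1(C)C | intermediate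
22 | 2-{2-[(1S,2S,4aS,6R,8aR)-6-bromo-2,5,5,8a-tetramethyl-2-[(triethylsilyl)oxy]decahydronaphthalen-1-yl]ethyl}-4,4,5,5-tetramethyl-1,3,2-dioxaborolane | CC1(C)OB(CC[C@H]2[C@]3(C)CC[C@@H](Br)C(C)(C)[C@H]3CC[C@]2(C)O[Si](CC)(CC)CC)OC1(C)C | intermediate
23 | (S)-but-3-en-2-ol | C=C[C@H](C)O | starting material
24 | (S)-but-3-en-2-yl N,N-diisopropylcarbamate | C=C[C@H](C)OC(=O)N(C(C)C)C(C)C | intermediate
25 | [(2S)-2-(diisopropylcarbamoyloxy)but-3-en-2-yl]lithium | C=C[C@]([Li])(C)OC(=O)N(C(C)C)C(C)C | intermediate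
26 | lithium boronate complex of 22 with 25: boron bears the (2S)-2-(diisopropylcarbamoyloxy)but-3-en-2-yl group and the alkyl group of 22 | C=C[C@](C)(OC(=O)N(C(C)C)C(C)C)[B-]1(CC[C@H]2[C@]3(C)CC[C@@H](Br)C(C)(C)[C@H]3CC[C@]2(C)O[Si](CC)(CC)CC)OC(C)(C)C(C)(C)O1.[Li+] | intermediate
27 | 2-[(3S)-5-[(1S,2S,4aS,6R,8aR)-6-bromo-2,5,5,8a-tetramethyl-2-[(triethylsilyl)oxy]decahydronaphthalen-1-yl]-3-methylpent-1-en-3-yl]-4,4,5,5-tetramethyl-1,3,2-dioxaborolane | C=C[C@](C)(B1OC(C)(C)C(C)(C)O1)CC[C@H]2[C@]3(C)CC[C@@H](Br)C(C)(C)[C@H]3CC[C@]2(C)O[Si](CC)(CC)CC | intermediate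
28 | (3R)-5-[(1S,2S,4aS,6R,8aR)-6-bromo-2,5,5,8a-tetramethyl-2-[(triethylsilyl)oxy]decahydronaphthalen-1-yl]-3-methylpent-1-en-3-ol | C=C[C@](C)(O)CC[C@H]1[C@]2(C)CC[C@@H](Br)C(C)(C)[C@H]2CC[C@]1(C)O[Si](CC)(CC)CC | intermediate
29 | (1S,2S,4aS,6R,8aR)-6-bromo-1-[(3R)-3-hydroxy-3-methylpent-4-en-1-yl]-2,5,5,8a-tetramethyldecahydronaphthalen-2-ol | C=C[C@](C)(O)CC[C@H]1[C@]2(C)CC[C@@H](Br)C(C)(C)[C@H]2CC[C@]1(C)O | target

**Totals**
Total step count: 16. Longest linear sequence: 15 steps (steps 1–13, 15 and 16; step 14 is a side branch).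

**Steps most likely to fail**

Step 11. The cycloaddition may discriminate poorly between the two diene faces (only the equatorial preference of C–Br steers it) and between endo and exo transition states. The silyl dienol ether may also be lost, or the free aldehyde may oligomerise, before ring closure. The fallback moves the cycloaddition to the ester oxidation level. It sets out from 15, which is heated in toluene (160–170 °C, sealed tube, BHT), the known thermal cyclisation of deca-2,8,10-trienoates. This should give methyl (1S,2S,4aS,6R,8aR)-6-bromo-2,5,5,8a-tetramethyl-2-[(triethylsilyl)oxy]-1,2,4a,5,6,7,8,8a-octahydronaphthalene-1-carboxylate F1, a robust ester from which diastereomers can be removed by chromatography. Reduction with i-Bu2AlH at −78 °C then comes back to the route at 18.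

Step 15. The lithiated allyl carbamate may lose configuration, borylation may occur at the γ-carbon, the 1,2-migration may stay incomplete, or boron may shift to the allyl terminus before oxidation. The fallback builds C13 by epoxidation chemistry and sets out from 22.
- Suzuki–Miyaura coupling of 22 with (E)-3-iodobut-2-en-1-ol (Pd(OAc)2, RuPhos, K3PO4, toluene/H2O, 80 °C) should give (2E)-5-[(1S,2S,4aS,6R,8aR)-6-bromo-2,5,5,8a-tetramethyl-2-[(triethylsilyl)oxy]decahydronaphthalen-1-yl]-3-methylpent-2-en-1-ol F2.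
- Sharpless asymmetric epoxidation (Ti(O-i-Pr)4, D-(−)-diethyl tartrate, t-BuOOH, 4 Å molecular sieves, CH2Cl2, −20 °C) should give [(2R,3R)-3-{2-[(1S,2S,4aS,6R,8aR)-6-bromo-2,5,5,8a-tetramethyl-2-[(triethylsilyl)oxy]decahydronaphthalen-1-yl]ethyl}-3-methyloxiran-2-yl]methanol F3, with the facial sense known for geraniol-type E-allylic alcohols.
- PPh3, I2 and imidazole convert F3 into triethyl{[(1S,2S,4aS,6R,8aR)-6-bromo-1-{2-[(2R,3S)-3-(iodomethyl)-2-methyloxiran-2-yl]ethyl}-2,5,5,8a-tetramethyldecahydronaphthalen-2-yl]oxy}silane F4.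
- Zinc dust in AcOH/EtOH opens the epoxide reductively with retention at C13 and comes back to the route at 28.

Step 4. The strongly basic propargyl anion may cause E2 loss of triflic acid (a 2-bromoalkene) or bromine participation instead of substitution. The fallback uses a soft enolate and sets out from 5.
- Alkylation of 5 with the sodium enolate of tert-butyl acetoacetate (NaH, THF/DMF, 0 °C) should give tert-butyl (4R)-2-acetyl-4-bromo-5,5-dimethylhept-6-enoate F5 (both C2 epimers).
- CF3CO2H in CH2Cl2, then gentle warming, cleaves the ester and decarboxylates to (5R)-5-bromo-6,6-dimethyloct-7-en-2-one F6.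
- Horner–Wadsworth–Emmons reaction with trimethyl phosphonoacetate and NaH in THF, with chromatographic removal of the minor Z isomer, comes back to the route at 11.

**Further compounds**
F1 | step 11 | methyl (1S,2S,4aS,6R,8aR)-6-bromo-2,5,5,8a-tetramethyl-2-[(triethylsilyl)oxy]-1,2,4a,5,6,7,8,8a-octahydronaphthalene-1-carboxylate | COC(=O)[C@H]1[C@]2(C)CC[C@@H](Br)C(C)(C)[C@H]2C=C[C@]1(C)O[Si](CC)(CC)CC
F2 | step 15 | (2E)-5-[(1S,2S,4aS,6R,8aR)-6-bromo-2,5,5,8a-tetramethyl-2-[(triethylsilyl)oxy]decahydronaphthalen-1-yl]-3-methylpent-2-en-1-ol | OC/C=C(\C)CC[C@H]1[C@]2(C)CC[C@@H](Br)C(C)(C)[C@H]2CC[C@]1(C)O[Si](CC)(CC)CC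
F3 | step 15 | [(2R,3R)-3-{2-[(1S,2S,4aS,6R,8aR)-6-bromo-2,5,5,8a-tetramethyl-2-[(triethylsilyl)oxy]decahydronaphthalen-1-yl]ethyl}-3-methyloxiran-2-yl]methanol | C[C@]1(CC[C@H]2[C@]3(C)CC[C@@H](Br)C(C)(C)[C@H]3CC[C@]2(C)O[Si](CC)(CC)CC)O[C@@H]1CO
F4 | step 15 | triethyl{[(1S,2S,4aS,6R,8aR)-6-bromo-1-{2-[(2R,3S)-3-(iodomethyl)-2-methyloxiran-2-yl]ethyl}-2,5,5,8a-tetramethyldecahydronaphthalen-2-yl]oxy}silane | C[C@]1(CC[C@H]2[C@]3(C)CC[C@@H](Br)C(C)(C)[C@H]3CC[C@]2(C)O[Si](CC)(CC)CC)O[C@@H]1CI
F5 | step 4 | tert-butyl (4R)-2-acetyl-4-bromo-5,5-dimethylhept-6-enoate | CC(=O)C(C[C@@H](Br)C(C)(C)C=C)C(=O)OC(C)(C)C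
F6 | step 4 | (5R)-5-bromo-6,6-dimethyloct-7-en-2-one | CC(=O)CC[C@@H](Br)C(C)(C)C=C
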